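**Retrosynthetic overview**
1. Target 29 ⇐ C2 carbinol 28 (ketone unveiled last) ⇐ α-alkyl acrylate 26, whose oxirane is closed by a new catalyst-controlled nucleophilic epoxidation.
2. 26 ⇐ C7 CH2CH2OH chain (oxidation, α-methylenation, esterification); the 5β/6α diester ⇐ SN2 opening of the 4-methylidene-5α,6α-epoxide 17 by (R)-2-methylbutanoate, then acylation of C6–OH.
3. 17 ⇐ tertiary allylic alcohol 9 (MeMgCl on the C4 enone, OH-directed epoxidation, Burgess dehydration once the five-membered ring is finished).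
4. C1 side chain and C2 oxygen ⇐ enol triflate 6 of ketone 5 (carbonylative coupling, CBS reduction, convex-face hydroboration).
5. Ring order: the five-membered ring is bought as cyclopent-2-enone; the six-membered ring and the cis fusion come from an enantioselective Diels–Alder reaction with diene 3; the oxirane is formed last.

Assumption and convention: 1, 2, 4, 18 and 20 are taken as purchasable; bicyclic compounds carry the indene numbering of the target (C1–C7a, C1′ = side-chain carbinol carbon), all are cis-fused with H-3a and H-7a on the β face (α = opposite face) and have the absolute configuration of 5; TBS = tert-butyldimethylsilyl.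

**Step 1**
Reactants: 1 3-(TBS-oxy)propanal; 2 diethyl allylphosphonate
Product: 3 tert-butyl[(3E)-hexa-3,5-dien-1-yloxy]dimethylsilane
Conditions: n-BuLi, THF, −78 °C; 1, DMPU, −78 → 23 °C
Reagents that add atoms: none
Why: Horner–Wadsworth–Emmons-type olefination of the allylphosphonate carbanion gives the (3E)-1,3-diene, and any (3Z) isomer cannot reach the s-cis form and is inert in step 2.

**Step 2**
Reactants: 3 diene; 4 cyclopent-2-en-1-one
Product: 5 (3aR,7S,7aR)-7-[2-(TBS-oxy)ethyl]-2,3,3a,4,7,7a-hexahydro-1H-inden-1-one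
Conditions: (S)-o-tolyl-CBS-oxazaborolidine (20 mol %), HNTf2 (16 mol %), CH2Cl2, −78 → −20 °C
Reagents that add atoms: none
Why: Oxazaborolidinium-catalysed asymmetric Diels–Alder reaction in which the substituted diene terminus bonds to the enone α-carbon ("ortho" rule) and the endo transition state places H-3a, H-7a and H-7 all cis, while the catalyst shields one enone face to fix the absolute configuration (the antipodal catalyst is used if the observed sense is opposite).

**Step 3**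
Reactants: 5 ketone
Product: 6 7α-[2-(TBS-oxy)ethyl]-3a,4,7,7a-tetrahydro-3H-inden-1-yl trifluoromethanesulfonate
Conditions: KN(SiMe3)2, THF, −78 °C; PhNTf2, −78 → 0 °C
Reagents that add atoms: N-phenylbis(trifluoromethanesulfonimide), O=S(=O)(N(c1ccccc1)S(=O)(=O)C(F)(F)F)C(F)(F)F
Why: Kinetic enolisation at the unhindered C2 methylene (not the ring-fusion C7a–H) and O-triflation give the C1=C2 enol triflate, which also masks the ketone; no stereocentre is touched.

**Step 4**
Reactants: 6 enol triflate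
Product: 7 4β-hydroxy-7α-[2-(TBS-oxy)ethyl]-3a,4,7,7a-tetrahydro-3H-inden-1-yl trifluoromethanesulfonate (4β major)
Conditions: SeO2 (0.5 equiv), t-BuOOH, CH2Cl2, 23 °C
Reagents that add atoms: tert-butyl hydroperoxide, CC(C)(C)OO
Why: Sharpless–Umbreit allylic oxidation (ene reaction, then 2,3-sigmatropic shift) hydroxylates the allylic CH2 (C4) of the electron-rich cyclohexene without moving the double bond and leaves the electron-poor enol triflate alone; the C4 configuration is erased in step 5.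

**Step 5**
Reactants: 7 allylic alcohol
Product: 8 4-oxo-7α-[2-(TBS-oxy)ethyl]-3a,4,7,7a-tetrahydro-3H-inden-1-yl trifluoromethanesulfonate
Conditions: Dess–Martin periodinane, NaHCO3, CH2Cl2, 0 → 23 °C
Reagents that add atoms: none
Why: Dess–Martin oxidation gives the C4 enone under neutral conditions that do not epimerise C3a or C7.

**Step 6**
Reactants: 8 enone
Product: 9 4α-hydroxy-4β-methyl-7α-[2-(TBS-oxy)ethyl]-3a,4,7,7a-tetrahydro-3H-inden-1-yl trifluoromethanesulfonate
Conditions: MeMgCl, CeCl3, THF, −78 °C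
Reagents that add atoms: methylmagnesium chloride, C[Mg]Cl
Why: Organocerium 1,2-addition to the enone from the convex β face (equatorial attack, away from the axial C7a–C1 bond and the α-oriented C3) sets C4 with CH3 β and OH α; the enol triflate is inert to the non-basic reagent.

**Step 7**
Reactants: 9 tertiary allylic alcohol
Product: 10 5α,6α-epoxy-4α-hydroxy-4β-methyl-7α-[2-(TBS-oxy)ethyl]-3a,4,5,6,7,7a-hexahydro-3H-inden-1-yl trifluoromethanesulfonate
Conditions: VO(acac)2 (5 mol %), t-BuOOH, CH2Cl2, 0 → 23 °C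
Reagents that add atoms: tert-butyl hydroperoxide, CC(C)(C)OO
Why: Hydroxyl-directed vanadium epoxidation delivers oxygen syn to the pseudoaxial 4α-OH, setting C5 and C6 as the α-epoxide (the face a peracid would not choose); the enol triflate is not epoxidised.

**Step 8**
Reactants: 10 epoxy triflate
Product: 11 1-{5α,6α-epoxy-4α-hydroxy-4β-methyl-7α-[2-(TBS-oxy)ethyl]-3a,4,5,6,7,7a-hexahydro-3H-inden-1-yl}ethan-1-one
Conditions: Pd(PPh3)4 (5 mol %), LiCl, Me4Sn, CO (1 atm), THF, 55 °C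
Reagents that add atoms: carbon monoxide, [C-]#[O+]; tetramethylstannane, C[Sn](C)(C)C
Why: Carbonylative Stille coupling (oxidative addition, CO insertion, methyl transfer, reductive elimination) turns the enol triflate into the 1-acetylcyclopentene under neutral conditions that spare epoxide and tertiary alcohol.

**Step 9**
Reactants: 11 methyl enone
Product: 12 (1S)-1-{5α,6α-epoxy-4α-hydroxy-4β-methyl-7α-[2-(TBS-oxy)ethyl]-3a,4,5,6,7,7a-hexahydro-3H-inden-1-yl}ethan-1-ol
Conditions: (R)-2-methyl-CBS-oxazaborolidine (0.2 equiv), BH3·SMe2, THF, −30 °C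
Reagents that add atoms: none
Why: Corey–Bakshi–Shibata reduction with the alkenyl group as the large substituent gives the (1′S)-allylic alcohol under reagent control.

**Step 10**
Reactants: 12 allylic alcohol
Product: 13 (1S)-1-{5α,6α-epoxy-4α-hydroxy-4β-methyl-7α-[2-(TBS-oxy)ethyl]-3a,4,5,6,7,7a-hexahydro-3H-inden-1-yl}ethyl acetate
Conditions: Ac2O, pyridine, DMAP (cat.), CH2Cl2, 0 °C
Reagents that add atoms: acetic anhydride, CC(=O)OC(C)=O
Why: Acylation of the secondary allylic alcohol with retention at C1′; the hindered tertiary C4–OH is not acetylated.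

**Step 11**
Reactants: 13 allylic acetate
Product: 15 (1S)-1-{5α,6α-epoxy-2β,4α-dihydroxy-4β-methyl-7α-[2-(TBS-oxy)ethyl]octahydro-1H-inden-1α-yl}ethyl acetate, via B-alkyl-9-BBN adduct 14 (not isolated)
Conditions: 9-BBN, THF, 60 °C; then 30% H2O2, aq. NaOAc, 0 → 23 °C
Reagents that add atoms: 9-borabicyclo[3.3.1]nonane, [H]B1C2CCCC1CCC2; hydrogen peroxide, OO
Why: Hydroboration–oxidation of the only remaining alkene adds H and B syn from the convex β face with boron at the less substituted C2, so H-1 is β (side chain α, cis to C7) and oxidation with retention gives the 2β-alcohol.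

**Step 12**
Reactants: 15 diol
Product: 16 (1S)-1-{2β-(TBS-oxy)-5α,6α-epoxy-4α-hydroxy-4β-methyl-7α-[2-(TBS-oxy)ethyl]octahydro-1H-inden-1α-yl}ethyl acetate
Conditions: TBSCl, imidazole, DMAP (cat.), DMF, 40 °C
Reagents that add atoms: tert-butyl(chloro)dimethylsilane, CC(C)(C)[Si](C)(C)Cl
Why: Silylation of the secondary C2–OH under non-acidic conditions (no Lewis acid that could trigger a semipinacol shift of the epoxy alcohol) leaves the tertiary C4–OH free.

**Step 13**
Reactants: 16 tertiary alcohol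
Product: 17 (1S)-1-{2β-(TBS-oxy)-5α,6α-epoxy-4-methylidene-7α-[2-(TBS-oxy)ethyl]octahydro-1H-inden-1α-yl}ethyl acetate
Conditions: Burgess reagent, toluene, 60 °C
Reagents that add atoms: none
Why: Burgess dehydration is a syn (Ei) elimination, and only the methyl hydrogens can become syn-coplanar with the 4α C–O bond (H-3a and H-5 are trans to it), so the exocyclic methylene forms and gives the vinyl epoxide.

**Step 14**
Reactants: 17 vinyl epoxide; 18 (2R)-2-methylbutanoic acid
Product: 19 (1S)-1-{2β-(TBS-oxy)-6α-hydroxy-4-methylidene-5β-[(2R)-2-methylbutanoyloxy]-7α-[2-(TBS-oxy)ethyl]octahydro-1H-inden-1α-yl}ethyl acetate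
Conditions: 18 (5 equiv), Cs2CO3 (0.2 equiv), DMF, 60 °C
Reagents that add atoms: none
Why: SN2 opening of the vinyl epoxide by carboxylate at the allylic carbon C5 from the open β face (inversion, trans-diaxial Fürst–Plattner course) sets C5 as the β-ester and frees the 6α-OH.

**Step 15**
Reactants: 19 hydroxy ester; 20 (2E)-3-methylpent-2-enoic acid
Product: 21 (1S)-1-{2β-(TBS-oxy)-4-methylidene-5β-[(2R)-2-methylbutanoyloxy]-6α-[(2E)-3-methylpent-2-enoyloxy]-7α-[2-(TBS-oxy)ethyl]octahydro-1H-inden-1α-yl}ethyl acetate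
Conditions: 2-methyl-6-nitrobenzoic anhydride, DMAP, Et3N, CH2Cl2, 23 °C
Reagents that add atoms: none
Why: Shiina mixed-anhydride esterification acylates the hindered axial 6α-OH with retention under conditions mild enough to keep the (E)-enoate geometry.

**Step 16**
Reactants: 21 bis-silyl ether
Product: 22 the 7α-(2-hydroxyethyl) compound (primary alcohol; C2 TBS ether kept)
Conditions: HF·pyridine, pyridine, THF, 0 °C
Reagents that add atoms: none
Why: Buffered fluoride cleaves the unhindered primary silyl ether much faster than the hindered secondary C2 silyl ether.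

**Step 17**
Reactants: 22 primary alcohol
Product: 23 the 7α-(2-oxoethyl) aldehyde
Conditions: Dess–Martin periodinane, NaHCO3, CH2Cl2, 0 → 23 °C
Reagents that add atoms: none
Why: Dess–Martin oxidation stops at the aldehyde and tolerates esters, alkenes and the silyl ether.

**Step 18**
Reactants: 23 aldehyde
Product: 24 the 7α-(3-oxoprop-1-en-2-yl) compound (2-substituted acrolein)
Conditions: 37% aq. CH2O, pyrrolidine (10 mol %), EtCO2H (10 mol %), i-PrOH, 45 °C
Reagents that add atoms: formaldehyde, C=O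
Why: Organocatalytic α-methylenation (enamine Mannich reaction, then amine elimination) installs the exocyclic CH2 next to the aldehyde without base-sensitive groups being exposed to strong base.

**Step 19**
Reactants: 24 enal
Product: 25 2-(indan-7α-yl)acrylic acid derivative
Conditions: NaClO2, NaH2PO4, 2-methylbut-2-ene, t-BuOH/H2O, 0 → 23 °C
Reagents that add atoms: sodium chlorite, [Na+].[O-]Cl=O
Why: Pinnick oxidation converts the enal to the acrylic acid while the alkene scavenger removes HOCl before it can attack the exocyclic methylene.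

**Step 20**
Reactants: 25 acid
Product: 26 methyl 2-(indan-7α-yl)acrylate derivative
Conditions: Me3SiCHN2, MeOH/toluene, 0 °C
Reagents that add atoms: (trimethylsilyl)diazomethane, C[Si](C)(C)C=[N+]=[N-]
Why: O-Methylation of the carboxylic acid by the diazo reagent is neutral and leaves the other three esters untouched.

**Step 21**
Reactants: 26 acrylate
Product: 27 methyl (2S)-2-{1α-[(1S)-1-acetoxyethyl]-2β-(TBS-oxy)-4-methylidene-5β-[(2R)-2-methylbutanoyloxy]-6α-[(2E)-3-methylpent-2-enoyloxy]octahydro-1H-inden-7α-yl}oxirane-2-carboxylate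
Conditions: Y(O-i-Pr)3 (10 mol %), 6,6′-[oxybis(ethane-2,1-diyloxy)]biphenyl-2,2′-diol (10 mol %, of the handedness that leads to the 2S oxirane), Ph3As=O (10 mol %), t-BuOOH, 4 Å MS, THF, 23 °C
Reagents that add atoms: tert-butyl hydroperoxide, CC(C)(C)OO
Why: Proposed new method: catalyst-controlled Weitz–Scheffer (nucleophilic) epoxidation of an α-branched 2-alkylacrylate ester, a substrate class with no established asymmetric variant, in which the ester binds the Lewis-acidic yttrium centre, the Y–OO-t-Bu ligand adds to the unhindered β-CH2 to give a yttrium ester enolate held in the chiral biaryldiolate pocket, and the stereodetermining attack of one enolate face on the peroxide oxygen (loss of t-BuO–) closes the oxirane and sets the quaternary (S) centre with the A(1,3)-minimised conformation at C7 reinforcing the catalyst, while the electron-rich exocyclic methylene and the hindered β,β-disubstituted enoate stay untouched; the closest known reaction is the yttrium–biaryldiol–Ph3As=O-catalysed epoxidation of β-substituted α,β-unsaturated esters with t-BuOOH.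

**Step 22**
Reactants: 27 silyl ether
Product: 28 the 2β-hydroxy glycidic ester
Conditions: HF·pyridine, THF, 23 °C
Reagents that add atoms: none
Why: Mildly acidic fluoride removes the secondary silyl ether without base, so the acetate cannot migrate and the electron-poor oxirane is not opened.

**Step 23**
Reactants: 28 alcohol
Product: 29 target, methyl (2S)-2-{(1R,3aS,5R,6R,7R,7aR)-1-[(1S)-1-acetoxyethyl]-4-methylidene-5-[(2R)-2-methylbutanoyloxy]-6-[(2E)-3-methylpent-2-enoyloxy]-2-oxooctahydro-1H-inden-7-yl}oxirane-2-carboxylate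
Conditions: Dess–Martin periodinane, NaHCO3, CH2Cl2, 0 °C
Reagents that add atoms: none
Why: Buffered Dess–Martin oxidation forms the C2 ketone last, under neutral conditions that neither epimerise the kinetically set C1 nor eliminate the β-acetoxy group.

**Compound list**
1 | 3-[(tert-butyldimethylsilyl)oxy]propanal | O=CCCO[Si](C)(C)C(C)(C)C | starting material
2 | diethyl allylphosphonate | C=CCP(=O)(OCC)OCC | starting material
3 | tert-butyl[(3E)-hexa-3,5-dien-1-yloxy]dimethylsilane | C=C/C=C/CCO[Si](C)(C)C(C)(C)C | intermediate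
4 | cyclopent-2-en-1-one | O=C1C=CCC1 | starting material
5 | (3aR,7S,7aR)-7-[2-(TBS-oxy)ethyl]-2,3,3a,4,7,7a-hexahydro-1H-inden-1-one | C1[C@H]2CCC(=O)[C@H]2[C@@H](CCO[Si](C)(C)C(C)(C)C)C=C1 | intermediate
6 | C1=C2 enol triflate of 5 | C1[C@H]2CC=C(OS(=O)(=O)C(F)(F)F)[C@H]2[C@@H](CCO[Si](C)(C)C(C)(C)C)C=C1 | intermediate
7 | 4β-hydroxy enol triflate | O[C@@H]1[C@H]2CC=C(OS(=O)(=O)C(F)(F)F)[C@H]2[C@@H](CCO[Si](C)(C)C(C)(C)C)C=C1 | intermediate
8 | 4-oxo enol triflate (C4 enone) | O=C1[C@H]2CC=C(OS(=O)(=O)C(F)(F)F)[C@H]2[C@@H](CCO[Si](C)(C)C(C)(C)C)C=C1 | intermediate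
9 | 4α-hydroxy-4β-methyl enol triflate | C[C@]1(O)[C@H]2CC=C(OS(=O)(=O)C(F)(F)F)[C@H]2[C@@H](CCO[Si](C)(C)C(C)(C)C)C=C1 | intermediate
10 | 5α,6α-epoxy-4α-hydroxy-4β-methyl enol triflate | C[C@]1(O)[C@H]2CC=C(OS(=O)(=O)C(F)(F)F)[C@H]2[C@@H](CCO[Si](C)(C)C(C)(C)C)[C@H]3O[C@H]31 | intermediate
11 | 1-acetyl epoxy alcohol (methyl enone) | C[C@]1(O)[C@H]2CC=C(C(C)=O)[C@H]2[C@@H](CCO[Si](C)(C)C(C)(C)C)[C@H]3O[C@H]31 | intermediate
12 | (1′S)-1-hydroxyethyl cyclopentene | C[C@]1(O)[C@H]2CC=C([C@H](C)O)[C@H]2[C@@H](CCO[Si](C)(C)C(C)(C)C)[C@H]3O[C@H]31 | intermediate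
13 | (1′S)-1-acetoxyethyl cyclopentene | C[C@]1(O)[C@H]2CC=C([C@H](C)OC(C)=O)[C@H]2[C@@H](CCO[Si](C)(C)C(C)(C)C)[C@H]3O[C@H]31 | intermediate
14 | 2β-(9-borabicyclo[3.3.1]nonan-9-yl) adduct of 13 (H-1 β) | C[C@]1(O)[C@H]2C[C@H](B5C6CCCC5CCC6)[C@@H]([C@H](C)OC(C)=O)[C@H]2[C@@H](CCO[Si](C)(C)C(C)(C)C)[C@H]3O[C@H]31 | intermediate
15 | 2β-hydroxy-1α-[(1S)-1-acetoxyethyl] epoxy alcohol | C[C@]1(O)[C@H]2C[C@H](O)[C@@H]([C@H](C)OC(C)=O)[C@H]2[C@@H](CCO[Si](C)(C)C(C)(C)C)[C@H]3O[C@H]31 | intermediate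
16 | 2β-TBS ether of 15 | C[C@]1(O)[C@H]2C[C@H](O[Si](C)(C)C(C)(C)C)[C@@H]([C@H](C)OC(C)=O)[C@H]2[C@@H](CCO[Si](C)(C)C(C)(C)C)[C@H]3O[C@H]31 | intermediate
17 | 4-methylidene-5α,6α-epoxide (vinyl epoxide) | C=C1[C@H]2C[C@H](O[Si](C)(C)C(C)(C)C)[C@@H]([C@H](C)OC(C)=O)[C@H]2[C@@H](CCO[Si](C)(C)C(C)(C)C)[C@H]3O[C@H]31 | intermediate
18 | (2R)-2-methylbutanoic acid | CC[C@@H](C)C(O)=O | starting material
19 | 5β-[(2R)-2-methylbutanoyloxy]-6α-hydroxy compound | C=C1[C@H]2C[C@H](O[Si](C)(C)C(C)(C)C)[C@@H]([C@H](C)OC(C)=O)[C@H]2[C@@H](CCO[Si](C)(C)C(C)(C)C)[C@@H](O)[C@@H]1OC(=O)[C@H](C)CC | intermediate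
20 | (2E)-3-methylpent-2-enoic acid | CC/C(C)=C/C(O)=O | starting material
21 | 5β,6α-diester, bis-TBS ether | C=C1[C@H]2C[C@H](O[Si](C)(C)C(C)(C)C)[C@@H]([C@H](C)OC(C)=O)[C@H]2[C@@H](CCO[Si](C)(C)C(C)(C)C)[C@@H](OC(=O)/C=C(\C)CC)[C@@H]1OC(=O)[C@H](C)CC | intermediate
22 | 7α-(2-hydroxyethyl) diester | C=C1[C@H]2C[C@H](O[Si](C)(C)C(C)(C)C)[C@@H]([C@H](C)OC(C)=O)[C@H]2[C@@H](CCO)[C@@H](OC(=O)/C=C(\C)CC)[C@@H]1OC(=O)[C@H](C)CC | intermediate
23 | 7α-(2-oxoethyl) diester | C=C1[C@H]2C[C@H](O[Si](C)(C)C(C)(C)C)[C@@H]([C@H](C)OC(C)=O)[C@H]2[C@@H](CC=O)[C@@H](OC(=O)/C=C(\C)CC)[C@@H]1OC(=O)[C@H](C)CC | intermediate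
24 | 7α-(3-oxoprop-1-en-2-yl) diester (enal) | C=C1[C@H]2C[C@H](O[Si](C)(C)C(C)(C)C)[C@@H]([C@H](C)OC(C)=O)[C@H]2[C@@H](C(=C)C=O)[C@@H](OC(=O)/C=C(\C)CC)[C@@H]1OC(=O)[C@H](C)CC | intermediate
25 | 7α-(1-carboxyethenyl) diester (acrylic acid) | C=C1[C@H]2C[C@H](O[Si](C)(C)C(C)(C)C)[C@@H]([C@H](C)OC(C)=O)[C@H]2[C@@H](C(=C)C(O)=O)[C@@H](OC(=O)/C=C(\C)CC)[C@@H]1OC(=O)[C@H](C)CC | intermediate
26 | 7α-[1-(methoxycarbonyl)ethenyl] diester (methyl acrylate) | C=C1[C@H]2C[C@H](O[Si](C)(C)C(C)(C)C)[C@@H]([C@H](C)OC(C)=O)[C@H]2[C@@H](C(=C)C(=O)OC)[C@@H](OC(=O)/C=C(\C)CC)[C@@H]1OC(=O)[C@H](C)CC | intermediate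
27 | methyl (2S)-oxirane-2-carboxylate, 2β-TBS ether | C=C1[C@H]2C[C@H](O[Si](C)(C)C(C)(C)C)[C@@H]([C@H](C)OC(C)=O)[C@H]2[C@@H]([C@@]3(C(=O)OC)CO3)[C@@H](OC(=O)/C=C(\C)CC)[C@@H]1OC(=O)[C@H](C)CC | intermediate
28 | 2β-hydroxy glycidic ester | C=C1[C@H]2C[C@H](O)[C@@H]([C@H](C)OC(C)=O)[C@H]2[C@@H]([C@@]3(C(=O)OC)CO3)[C@@H](OC(=O)/C=C(\C)CC)[C@@H]1OC(=O)[C@H](C)CC | intermediate
29 | CNP0251769.2 | C=C1[C@H]2CC(=O)[C@@H]([C@H](C)OC(C)=O)[C@H]2[C@@H]([C@@]2(C(=O)OC)CO2)[C@@H](OC(=O)/C=C(\C)CC)[C@@H]1OC(=O)[C@H](C)CC | target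

**Totals**
Total step count: 23. Longest linear sequence: 23 steps (1 and 2 to 29); 4, 18 and 20 enter as purchased building blocks.

**Three steps most likely to fail**

Step 2 (enantioselective Diels–Alder with a sluggish dienophile): the fallback uses a chiral-pool dienophile instead of a chiral catalyst. It sets out from 3 and comes back at 5. Diene 3 is heated (toluene, 110 °C) with commercial (4R)-4-[(tert-butyldimethylsilyl)oxy]cyclopent-2-en-1-one F1; addition anti to the silyloxy group with the same endo and regiochemical preference gives the 3β-silyloxy adduct F2. DBU (CH2Cl2, 23 °C) eliminates silanol to the ring-fused cyclopent-2-enone F3, and conjugate reduction with [(Ph3P)CuH]6 (wet benzene) gives 5.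

Step 14 (the carboxylate may attack the exocyclic CH2 in SN2′ fashion or react slowly): the fallback separates ring opening from acylation. It sets out from 17 and comes back at 19. Hydrolysis of 17 (Sc(OTf)3 5 mol %, THF/H2O, 0 °C) opens the vinyl epoxide at the allylic carbon with inversion to the trans-diaxial 5β,6α-diol F4. The less hindered allylic 5β-OH is then acylated selectively with 18 (EDC·HCl, DMAP, CH2Cl2, −20 °C) to give 19.

Step 21 (the proposed new epoxidation; risks are low conversion of the α-branched acrylate or a mismatched substrate bias): the fallback uses a Sharpless asymmetric epoxidation at the alcohol oxidation level. It sets out from 24 and comes back at 27, bypassing 25 and 26. Luche reduction of enal 24 (NaBH4, CeCl3·7H2O, MeOH, −40 °C) gives the 2-substituted allylic alcohol F5. Epoxidation with Ti(O-i-Pr)4, D-(−)-diethyl tartrate and t-BuOOH (4 Å MS, CH2Cl2, −20 °C) gives the (2R)-epoxy alcohol F6 under reagent control; only the allylic alcohol alkene reacts. TEMPO/PhI(OAc)2 in MeCN/H2O oxidises F6 to the epoxy acid F7, and Me3SiCHN2 (MeOH/toluene, 0 °C) gives 27.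

**Further compounds**
F1 | step 2 | (4R)-4-[(tert-butyldimethylsilyl)oxy]cyclopent-2-en-1-one | O=C1C=C[C@H](O[Si](C)(C)C(C)(C)C)C1
F2 | step 2 | 3β-(TBS-oxy) derivative of ketone 5 | C1[C@H]2[C@H](O[Si](C)(C)C(C)(C)C)CC(=O)[C@H]2[C@@H](CCO[Si](C)(C)C(C)(C)C)C=C1
F3 | step 2 | 2,3-didehydro derivative of 5 (7α-[2-(TBS-oxy)ethyl]-3a,4,7,7a-tetrahydro-1H-inden-1-one) | C1[C@H]2C=CC(=O)[C@H]2[C@@H](CCO[Si](C)(C)C(C)(C)C)C=C1
F4 | step 14 | 5β,6α-diol from vinyl epoxide 17 | C=C1[C@H]2C[C@H](O[Si](C)(C)C(C)(C)C)[C@@H]([C@H](C)OC(C)=O)[C@H]2[C@@H](CCO[Si](C)(C)C(C)(C)C)[C@@H](O)[C@@H]1O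
F5 | step 21 | 7α-(3-hydroxyprop-1-en-2-yl) diester (allylic alcohol) | C=C1[C@H]2C[C@H](O[Si](C)(C)C(C)(C)C)[C@@H]([C@H](C)OC(C)=O)[C@H]2[C@@H](C(=C)CO)[C@@H](OC(=O)/C=C(\C)CC)[C@@H]1OC(=O)[C@H](C)CC
F6 | step 21 | 7α-[(2R)-2-(hydroxymethyl)oxiran-2-yl] diester (epoxy alcohol) | C=C1[C@H]2C[C@H](O[Si](C)(C)C(C)(C)C)[C@@H]([C@H](C)OC(C)=O)[C@H]2[C@@H]([C@@]3(CO)CO3)[C@@H](OC(=O)/C=C(\C)CC)[C@@H]1OC(=O)[C@H](C)CC
F7 | step 21 | 7α-[(2S)-2-carboxyoxiran-2-yl] diester (epoxy acid) | C=C1[C@H]2C[C@H](O[Si](C)(C)C(C)(C)C)[C@@H]([C@H](C)OC(C)=O)[C@H]2[C@@H]([C@@]3(C(O)=O)CO3)[C@@H](OC(=O)/C=C(\C)CC)[C@@H]1OC(=O)[C@H](C)CC
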